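## Retrosynthetic overview

1. Target 9 ⇒ acyclic methyl (Z)-3,6-dioxodocos-4-enoate 8, the presumed polyketide precursor: intramolecular aldol of the β-keto ester carbon onto the C6 ketone, made enantioselective by a chiral bifunctional base; both stereocentres arise here.
2. 8 ⇒ 2,5-disubstituted furan 6: the furan is a masked cis-ene-1,4-dione, opened by singlet oxygen/Me2S (endoperoxide 7) in the same flask as the aldol.
3. 6 ⇒ 2-hexadecylfuran 4 + methyl iodoacetate 5: radical C–H alkylation at furan C5.
4. 4 ⇒ furan 1 + 1-bromohexadecane 2: lithiation/alkylation.
5. Ring order: only one ring is built, the cyclopentenone, in the last step; the furan ring is bought and opened.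

The squaramide in step 3 is used as the pseudo-enantiomer, quinine- or quinidine-derived, that delivers the (1R,2R) product; the sense of induction is not secured by precedent on this substrate and is checked on the first run by chiral HPLC against the racemate.

## Route

Step 1
Reactants: 1 furan; 2 1-bromohexadecane
Product: 4 2-hexadecylfuran, via 2-furyllithium 3 (not isolated)
Conditions: 1 (1.3 equiv), n-BuLi (1.2 equiv), THF, −78 → 0 °C, 1 h; then 2 (1.0 equiv), 0 °C → rt, 16 h
Reagents that add atoms: none
Why: α-lithiation of furan next to the ring oxygen followed by SN2 alkylation of the 2-furyllithium with a primary bromide; no stereocentre is formed.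

Step 2
Reactants: 4 2-hexadecylfuran; 5 methyl iodoacetate
Product: 6 methyl 2-(5-hexadecylfuran-2-yl)acetate
Conditions: 4 (3 equiv, excess recovered), 5 (1 equiv), FeSO4·7H2O (0.3 equiv), 30% aq. H2O2 (2 equiv, slow addition), DMSO/CH2Cl2 1:1, 20 °C
Reagents that add atoms: none
Why: Minisci-type homolytic aromatic substitution under Fenton conditions: HO• (from H2O2 and divalent iron) cleaves DMSO to CH3•, which abstracts iodine from 5, and the electrophilic •CH2CO2Me radical adds to the free, electron-rich C5 of the 2-alkylfuran before oxidation by trivalent iron and proton loss restore the furan; no stereocentre is formed.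

Step 3
Reactants: 6 methyl 2-(5-hexadecylfuran-2-yl)acetate
Product: 9 methyl (1R,2R)-2-hexadecyl-2-hydroxy-5-oxocyclopent-3-ene-1-carboxylate, via furan endoperoxide 7 (not isolated), via (Z)-enedione keto ester 8 (not isolated)
Conditions: O2, tetraphenylporphyrin (1 mol %), white LED, CH2Cl2, −78 °C; Ar purge, Me2S (2 equiv), −78 → −30 °C; then squaramide from 9-amino-9-deoxy-epi-quinine or 9-amino-9-deoxy-epi-quinidine and 3,5-bis(trifluoromethyl)aniline (10 mol %, the pseudo-enantiomer that furnishes the 1R,2R product), toluene, −40 °C, 24–48 h; AcOH quench at −40 °C
Reagents that add atoms: oxygen (used as singlet oxygen), O=O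
Why: Proposed new method: the [4+2] photooxygenation of a 2,5-dialkylfuran and Me2S reduction of endoperoxide 7 are known and unmask the (Z)-ene-1,4-dione 8 under neutral conditions with the cis geometry the ring closure needs; new is that the 5-(enolexo)-exo-trig intramolecular aldol addition of 8 (C2 of 8 onto the C6 ketone, giving ring C1 and ring C2) is held back at low temperature and then run by a bifunctional cinchona squaramide, whose quinuclidine deprotonates the β-keto ester while the squaramide N–H pair hydrogen-bonds the C6 ketone, so the ion-paired enolate attacks one enantioface of that ketone and sets the tertiary carbinol centre (R) under catalyst control; the C1 centre lies between ketone and ester, epimerises under the same amine and settles (R) as the cis-hydroxy ester (O–H···O=C hydrogen bond, chain trans to CO2Me); closest known reaction types are cinchona-alkaloid-catalysed enantioselective aldol additions of 1,3-dicarbonyl compounds to activated ketones (interrupted Feist–Bénary reaction, squaramide-catalysed β-keto ester/isatin aldol) and the racemic base-triggered cyclisation of such enedione keto esters.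

## Compound list

1 | furan | c1ccoc1 | starting material
2 | 1-bromohexadecane | CCCCCCCCCCCCCCCCBr | starting material
3 | 2-furyllithium | [Li]c1ccco1 | intermediate (not isolated)
4 | 2-hexadecylfuran | CCCCCCCCCCCCCCCCc1ccco1 | intermediate
5 | methyl iodoacetate | COC(=O)CI | starting material
6 | methyl 2-(5-hexadecylfuran-2-yl)acetate | CCCCCCCCCCCCCCCCc1ccc(CC(=O)OC)o1 | intermediate
7 | methyl 2-(4-hexadecyl-2,3,7-trioxabicyclo[2.2.1]hept-5-en-1-yl)acetate (racemic) | CCCCCCCCCCCCCCCCC12C=CC(CC(=O)OC)(OO1)O2 | intermediate (not isolated)
8 | methyl (4Z)-3,6-dioxodocos-4-enoate | CCCCCCCCCCCCCCCCC(=O)/C=C\C(=O)CC(=O)OC | intermediate (not isolated)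
9 | methyl (1R,2R)-2-hexadecyl-2-hydroxy-5-oxocyclopent-3-ene-1-carboxylate (hydroxyl cis to CO2Me) | CCCCCCCCCCCCCCCC[C@@]1(O)C=CC(=O)[C@@H]1C(=O)OC | target

## Step count and risks

Total step count: 3. Longest linear sequence: 3 steps (1 → 4 → 6 → 9).

Steps most likely to fail, most risky first:

Step 3. The risks are a racemic background cyclisation of 8 before or beside the catalysed path, Z→E isomerisation of the enedione by the amine (the E isomer cannot close), low enantioselectivity, and erosion by retro-aldol on warming. The fallback gives up catalyst control and resolves instead. It sets out from 6: the same photooxygenation and Me2S reduction are followed by Et3N (10 mol %) in CH2Cl2 at 0 °C, which gives the cis-hydroxy ester as a racemate, that is 9 together with methyl (1S,2S)-2-hexadecyl-2-hydroxy-5-oxocyclopent-3-ene-1-carboxylate F4. Preparative supercritical-fluid chromatography on an amylose tris(3,5-dimethylphenylcarbamate) phase removes F4, and the route is rejoined at 9.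

Step 2. The risks are poor solubility of the lipophilic furan in the DMSO medium, low conversion, and oxidative damage of the electron-rich furan by HO•. The fallback replaces the radical C–H substitution by halogenation and cross-coupling. It sets out from 4: NBS in DMF at 0 °C gives 2-bromo-5-hexadecylfuran F2, which is used at once. The Reformatsky reagent (2-methoxy-2-oxoethyl)zinc bromide F3 is made from methyl bromoacetate and zinc dust in THF and coupled with F2 under Pd(dba)2/P(t-Bu)3 (2 mol % each, THF, rt), an arylation of a zinc ester enolate at zerovalent palladium. This gives 6, where the route is rejoined.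

Step 1. The risks are slow SN2 reaction of the long-chain bromide with 2-furyllithium, competing elimination to 1-hexadecene, and some 2,5-dialkylation. The fallback reverses the polarity of the coupling. It sets out from 2: magnesium turnings in THF give hexadecylmagnesium bromide F1, which undergoes Kumada coupling with commercial 2-bromofuran under NiCl2(dppp) (2 mol %, THF, 0 °C → rt). This gives 4, where the route is rejoined.

## Further compounds

F1 | step 1 | hexadecylmagnesium bromide | CCCCCCCCCCCCCCCC[Mg]Br
F2 | step 2 | 2-bromo-5-hexadecylfuran | CCCCCCCCCCCCCCCCc1ccc(Br)o1
F3 | step 2 | (2-methoxy-2-oxoethyl)zinc bromide | COC(=O)C[Zn]Br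
F4 | step 3 | methyl (1S,2S)-2-hexadecyl-2-hydroxy-5-oxocyclopent-3-ene-1-carboxylate | CCCCCCCCCCCCCCCC[C@]1(O)C=CC(=O)[C@H]1C(=O)OC
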